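The constants used here stand for no real mixture; the result is computed.

- In a one-step world, substrate meets coupling partner, product appears and the account closes; in this scheme the coupling partner meets the target as well, so I kept a ledger.

common to all: substrate 1.0 mM; time 15 min
- south: coupling partner 0.500 equiv
- north-east: coupling partner 1.00 equiv
- south-west: coupling partner 2.00 equiv
- east: coupling partner 4.00 equiv

1. amount of target at the end, in percent of the substrate charged for south, north-east, south-west, east, in this order
2. how the row runs (rises all the way / falls, then rises / hardly changes / rises, then falls / falls all the way)

- "hardly changes" means that all values lie within two and a half points (for a concentration: within two and a half percent of the largest)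
- run time (south): 15 min
- a step back or a flat step of under half a point counts as no turn

    intermediate B ⇌ target (K1 = 16, k1 = 0.11 /s)
    substrate + coupling partner ⇌ intermediate C (K2 = 200 /M, k2 = 0.34 /M/s)
    substrate + coupling partner → intermediate A (k3 = 14 /M/s)
    intermediate A ⇌ intermediate B (K4 = 0.99, k4 = 0.0018 /s)
    coupling partner + target → over-reaction product (k5 = 34 /M/s)

- I opened the ledger on east, where substrate is the limiting reagent: its 1.0 mM stood against 4.00 mM of coupling partner.
- First entry: I reckoned that substrate became intermediate A with a half-life near 0.206 min, with the coupling partner as charged, which is far shorter than the 6.42 min of step 4 forward, so I booked the charge as intermediate A at the start.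
- Side entry: the forward run of step 2 went at 2.43% of the rate of step 3, and I left that in the intermediate A column, since intermediate C can return.
- Second entry: ignoring the way back, I let intermediate A release its content at 0.0018 /s, so I reckoned that 19.8% of it stayed after 15 min.
- Intermediate B passed on with a half-life of 0.105 min, far shorter than 6.42 min, so I gave it no column.
- Third entry: whatever reached over-reaction product cost a second coupling partner, so I reckoned east at about 2.20 mM of coupling partner at the end.
- In east that one concentration sets the order of the target's loss, which is pseudo-first-order at 34 /M/s times [coupling partner], with a half-life near 0.155 min, far shorter than 6.42 min.
- So I put the target in east where feed equals loss, and I named [target]/[intermediate A] = k4/(k5[coupling partner]) the standing ratio; with 2.20 mM it came to 0.0241.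
- Closing the books, I entered for east 0.477% as target and about 79.7% as over-reaction product.
- South and north-east have no excess of coupling partner over substrate to enter in the ratio, so my reckoning stopped there.
- The forecast gave 24%, 32%, 4.5% and 0.5%, a row that rises, then falls, on the ground that “with excess partner the target sits at a small steady level that shrinks as the excess grows”, and my east figure lies close to its last value.
- The simulation gave 28.2%, 37.7%, 4.24% and 0.518%, a row that rises, then falls. At 15.0 min, east held 55.7% of its coupling partner, about 2.23 mM, and 21.4% as intermediate A. The standing ratio 0.0241 times that intermediate A gives 0.516% as target. South-west held 14.4% of its coupling partner, or 0.287 mM, which raises the ratio to 0.184. With 22.8% as intermediate A, that gives 4.19% as target, and the south-west flask stood at 4.24%.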